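The data are calculated for substances that don't exist, and the scatter is random.

Reading the ring's loss off its own fall is the trap. In Thursday's run the ring falls at 0.0134 min⁻¹ from 60.0 min to 90.0 min, but at the start of that stretch 3.8 % of activated form was still there to feed it.

| setting | Thursday's | Sunday's | beta | theta |
|---|---|---|---|---|
| starting material | 0.20 M | 0.80 M | 0.40 M | 0.40 M |
| gas | 15 mM (held) | 15 mM (held) | 15 mM (held) | 15 mM (held) |
| remark | run made earlier | run made earlier |  |  |
| time |  |  | 2.0 h | 4.0 h |

| run | time / min | over-reaction product / % | starting material / % | activated form / % | ring / % | open dimer / % |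
|---|---|---|---|---|---|---|
| Thursday's | 5.00 | 0.5 | 63.8 | 27.7 | 5.1 | 2.9 |
| Thursday's | 15.0 | 2.9 | 21.8 | 38.6 | 28.0 | 9.3 |
| Thursday's | 25.0 | 7.8 | 6.5 | 26.9 | 45.9 | 12.8 |
| Thursday's | 40.0 | 19.6 | 1.6 | 10.9 | 54.4 | 12.2 |
| Thursday's | 60.0 | 36.3 | 0.4 | 3.8 | 47.3 | 11.8 |
| Thursday's | 80.0 | 50.4 | 0.8 | 0 | 37.2 | 11.6 |
| Thursday's | 90.0 | 55.3 | 0 | 1.2 | 31.6 | 11.9 |
| Sunday's | 5.00 | 0.2 | 76.2 | 14.4 | 3.2 | 6.6 |
| Sunday's | 15.0 | 1.0 | 31.9 | 23.9 | 16.6 | 28.0 |
| Sunday's | 25.0 | 2.4 | 11.5 | 20.4 | 29.1 | 36.0 |
| Sunday's | 40.0 | 10.9 | 1.8 | 10.8 | 38.1 | 38.5 |
| Sunday's | 60.0 | 22.0 | 0.9 | 4.1 | 36.5 | 39.1 |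
| Sunday's | 80.0 | 31.5 | 0.8 | 0.7 | 28.4 | 38.9 |
| Sunday's | 90.0 | 36.3 | 0 | 0 | 23.6 | 39.3 |

(scatter of a reading: 0.5 percentage points)

- percentages count the starting material that a species holds: one open dimer counts as two
- at the start none of activator is dissolved
- steps that have been proposed: starting material + activator -> activated form; activated form -> ring; starting material + activated form -> open dimer; gas <-> activator; activator + ring -> over-reaction product

- which of these there is most of at the end, counted by the starting material in it, beta (ring / open dimer / over-reaction product / activated form)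
- which of these there is most of at the end, counted by the starting material in it, theta (ring / open dimer / over-reaction product / activated form)
- final amount of the leader among these, as a percentage of the starting material charged, in beta
- final amount of the leader among these, as a percentage of the starting material charged, in theta

The decision for a charge of 0.40 M is whether to stop at 2.0 h or leave the flask to 4.0 h. A better measure is the ring clearance constant, the over-reaction product gained per minute over those last readings divided by the mean ring standing, averaged over both runs: 0.0161 min⁻¹ on Thursday and 0.0159 min⁻¹ on Sunday, so 0.0160 min⁻¹. That reads higher than the ring's own fall. Charges of 0.20 M and 0.80 M give nearly the same value, so I treat this late loss as pseudo-first-order in ring, with activator the concentration behind it. The ring's half-life is then 43.4 min.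

Open dimer stops growing in both runs, and its odds against the rest should rise with the charge. Since 0.40 M is the geometric middle of the two charges, I take the geometric middle of the odds. That gives 22.8 % dimer and a pool of 77.2 % for ring plus over-reaction product.

At 90.0 min the ring's share of that pool reads 36.4 % and 39.4 %, mean 37.9 %, and it shrinks at 0.0160 min⁻¹. So I expect over-reaction product to lead with 59.1 % in beta and 74.5 % in theta. The longer wait is 2.76 half-lives and, in this reckoning, moves 15 percentage points from ring to over-reaction product, so you leave the flask to 4.0 h if you want over-reaction product and stop at 2.0 h if you want ring.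

The forecast names over-reaction product in both flasks, at 58.5 % and 74 %, a little below mine, and says the runs suggest that “dissolved activator is depleted because gas transfer can't keep up”.

    starting material + activator → activated form (k = 7.89 M⁻¹ min⁻¹)
    activated form → ring (k = 0.0715 min⁻¹)
    starting material + activated form → open dimer (k = 0.124 M⁻¹ min⁻¹)
    gas ⇌ activator, rate k4*(csat - [activator]) (kL = 3.95 min⁻¹)
    activator + ring → over-reaction product (k = 1.08 M⁻¹ min⁻¹)

The flask gives over-reaction product as leader in beta and over-reaction product in theta, at 58.7 % and 74.4 %. At 2.00 h in beta, activator stands at 0.0147 M against a gas level of 15 mM, made 1.00 times as fast as it is used. Put 0.0160 min⁻¹ on beta's ring of 18.4 % for the 2.00 h up to theta and you get 2.70 %, where theta holds 2.69 %.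

Left until 5.0 h, the same flask should lose ring from theta's level to 1.03 %. Computed, it holds 1.02 % of ring and 76.1 % of over-reaction product.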